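**Plan**

- Retrosynthesis: the silylene and the two benzyl ethers are removed first. The C7–aryl bond and the C6–O bond are then cut back to a C6=C7 vinyl group. Last, C1=C2 and C6=C7 are cut together, which gives a guaiacyl styrene and a five-membered ring.
- Enabling feature: atoms C2–C3(O)–C4–C5(O)–C6 with their syn 3,5-diol are a masked meso cis-cyclopent-4-ene-1,3-diol whose two alkene carbons are C2 and C6. C1, bonded to the guaiacyl ring, is the α-carbon of a styrene.
- Forward: the diol is bridged by silicon to a strained 2,4-dioxa-3-silabicyclo[3.2.1]oct-6-ene. Ring-opening cross-metathesis with the styrene unrolls the cyclopentene into the C1–C7 chain; no ring is closed and the dioxasilinane stays as protecting ring.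
- Diboration, Suzuki coupling and oxidation then add O6 and the second arene at C7. Hydrogenation and desilylation finish the synthesis.
- Stereochemistry: the syn C3/C5 relation is the cis relation of the ring. Its absolute sense comes from a chiral Mo alkylidene that chooses between the two enantiotopic alkene carbons. C6 comes from a chiral phosphonite on platinum and is retained through C–B oxidation.

Key step: step 3

Remark on the chemistry: locants C1–C7 are those of the heptane chain of the target (C1 on the guaiacyl ring). The sense of induction of the Mo diolate (step 3) and of the phosphonite (step 4) cannot be derived for this substrate class. The (S)-diolate and the (S,S)-phosphonite are written; the mirror-image ligand is to be used in either step if the first run shows the opposite sense.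

**Route**

Step 1
Reactants: 1 cis-cyclopent-4-ene-1,3-diol (meso); 2 di-tert-butylsilyl bis(trifluoromethanesulfonate)
Product: 3 (1R,5S)-3,3-di-tert-butyl-2,4-dioxa-3-silabicyclo[3.2.1]oct-6-ene (meso)
Conditions: 2 (1.05 equiv, slow addition), 2,6-lutidine (2.5 equiv), CH2Cl2 (high dilution), 0 °C to rt
Reagents that add atoms: di-tert-butylsilyl bis(trifluoromethanesulfonate) (2), CC(C)(C)[Si](OS(=O)(=O)C(F)(F)F)(OS(=O)(=O)C(F)(F)F)C(C)(C)C
Why: Silylene formation from a 1,3-diol and a dialkylsilyl bis(triflate) with an amine base is standard; the two cis hydroxyl groups can both reach pseudo-axial positions of the cyclopentene envelope so that the long Si–O bonds span them, dilution favours the bridged monomer over oligomers, and the product stays meso with no stereocentre touched.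

Step 2
Reactants: 4 2-methoxy-4-vinylphenol; 5 benzyl bromide
Product: 6 1-(benzyloxy)-2-methoxy-4-vinylbenzene
Conditions: BnBr (1.1 equiv), K2CO3 (1.5 equiv), DMF, BHT (trace), rt
Reagents that add atoms: benzyl bromide (5), BrCc1ccccc1
Why: Williamson etherification of the phenoxide with benzyl bromide; room temperature and a radical inhibitor should keep the styrene from polymerising.

Step 3
Reactants: 3 (1R,5S)-3,3-di-tert-butyl-2,4-dioxa-3-silabicyclo[3.2.1]oct-6-ene; 6 1-(benzyloxy)-2-methoxy-4-vinylbenzene
Product: 7 (4R,6S)-4-[(E)-2-(4-benzyloxy-3-methoxyphenyl)ethenyl]-2,2-di-tert-butyl-6-ethenyl-1,3,2-dioxasilinane, the 3,5-O-di-tert-butylsilylene of the (1E,3R,5S)-1-arylhepta-1,6-diene-3,5-diol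
Conditions: Mo(N-2,6-iPr2C6H3)(CHCMe2Ph)[(S)-3,3'-di-tert-butyl-5,5',6,6'-tetramethylbiphenyl-2,2'-diolate] (5 mol%), 6 (3 equiv), C6H6, 22 °C, slow addition of 3, inert atmosphere
Reagents that add atoms: none
Why: Proposed new method: the neophylidene is first exchanged by 6 for the Mo benzylidene, which adds by [2+2] cycloaddition to the strained ring alkene of 3 on its exo face (opposite the O–Si–O bridge and its tert-butyl groups); cycloreversion of the molybdacyclobutane opens the cyclopentene, and the new alkylidene at the future C6 is released as a vinyl group by a second molecule of 6, which regenerates the benzylidene, so that C1=C2 carries the aryl group and C6=C7 is terminal. The closest known reaction type is the enantioselective ring-opening cross-metathesis of meso norbornenes and 8-oxabicyclo[3.2.1]oct-6-enes with styrenes under chiral Mo diolate or chiral Ru carbene catalysis; a 2,4-dioxa-3-silabicyclo[3.2.1]oct-6-ene has not been opened in this way, but the same kind of strain release should drive it. No ring is closed: the five-membered carbocycle is cleaved and the six-membered 1,3,2-dioxasilinane that was part of the bicycle is left as a monocycle. C3 and C5 are present in 3 as a cis pair, so their syn relation is inherited from the ring, and their absolute configuration (3R,5S in 7) is decided by the chiral biphenolate on Mo, which selects one of the two enantiotopic alkene carbons for bonding to the benzylidene carbon. The step needs this enantiotopic-group selectivity and a preference for one ring opening followed by chain transfer to 6 over polymerisation; the rigid bicycle exposes a single face and holds the two alkene carbons in mirror-image surroundings that the chiral pocket can tell apart, while excess 6, slow addition of 3 and the low reactivity of product alkenes that both sit next to an oxygen-bearing carbon of a bulky silylene should hold the reaction at the one-to-one adduct. The geometry of C1=C2 is without consequence because this alkene is hydrogenated in step 5.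

Step 4
Reactants: 7 the diene silylene from step 3; 8 bis(pinacolato)diboron; 9 1-(benzyloxy)-4-bromobenzene
Product: 12 (1E,3R,5S,6S)-1-(4-benzyloxy-3-methoxyphenyl)-7-(4-benzyloxyphenyl)hept-1-ene-3,5,6-triol 3,5-O-di-tert-butylsilylene, via 6,7-bis(pinacolboronate) 10 (not isolated), via C6 pinacolboronate 11 (not isolated)
Conditions: Pt(dba)3 (3 mol%), (S,S)-3,5-diisopropylphenyl-TADDOL phenylphosphonite (3.6 mol%), B2pin2 (1.05 equiv), THF, 60 °C; then Pd(OAc)2 (2 mol%), RuPhos (2 mol%), 9 (1.1 equiv), KOH (3 equiv), THF/H2O 10:1, 70 °C; then 3 M NaOH, 30% H2O2, 0 °C to rt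
Reagents that add atoms: hydrogen peroxide, OO
Why: Known diboration/cross-coupling cascade of terminal alkenes: zerovalent platinum with the chiral phosphonite adds B–B across the monosubstituted C6=C7 alkene only (the 1,2-disubstituted C1=C2 alkene is far less reactive), the ligand sets C6 by face selection, the primary C7–B bond alone transmetalates to palladium (Suzuki–Miyaura coupling, assisted by the neighbouring boronate), and H2O2/NaOH oxidises the C6–B bond with retention to give the 6S alcohol syn to O5.

Step 5
Reactants: 12 the C6 alcohol from step 4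
Product: 13 (3S,5S,6S)-1-(4-hydroxy-3-methoxyphenyl)-7-(4-hydroxyphenyl)heptane-3,5,6-triol 3,5-O-di-tert-butylsilylene
Conditions: H2 (1 atm), 10% Pd/C, EtOAc/EtOH 1:1, rt
Reagents that add atoms: none
Why: Heterogeneous hydrogenation saturates C1=C2 and cleaves both aryl benzyl ethers by hydrogenolysis, while the silylene and the secondary alcohol are inert and no stereocentre is involved.

Step 6
Reactants: 13 the silylene-protected triol from step 5
Product: 14 (3S,5S,6S)-1-(4-hydroxy-3-methoxyphenyl)-7-(4-hydroxyphenyl)heptane-3,5,6-triol (CNP0232775.1)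
Conditions: HF·pyridine, pyridine, THF, 0 °C to rt
Reagents that add atoms: none
Why: Fluoride-driven cleavage of both Si–O bonds (strong Si–F bond) under buffered, weakly acidic conditions that leave the triol and the phenols untouched; no stereocentre is affected.

**Compound list**

1 | cis-cyclopent-4-ene-1,3-diol (meso) | C1=C[C@H](O)C[C@@H]1O | starting material
2 | di-tert-butylsilyl bis(trifluoromethanesulfonate) | CC(C)(C)[Si](OS(=O)(=O)C(F)(F)F)(OS(=O)(=O)C(F)(F)F)C(C)(C)C | starting material
3 | (1R,5S)-3,3-di-tert-butyl-2,4-dioxa-3-silabicyclo[3.2.1]oct-6-ene (meso) | C1=C[C@H]2C[C@@H]1O[Si](C(C)(C)C)(C(C)(C)C)O2 | intermediate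
4 | 2-methoxy-4-vinylphenol | COc1cc(C=C)ccc1O | starting material
5 | benzyl bromide | BrCc1ccccc1 | starting material
6 | 1-(benzyloxy)-2-methoxy-4-vinylbenzene | COc1cc(C=C)ccc1OCc1ccccc1 | intermediate
7 | (4R,6S)-4-[(E)-2-(4-benzyloxy-3-methoxyphenyl)ethenyl]-2,2-di-tert-butyl-6-ethenyl-1,3,2-dioxasilinane | COc1cc(/C=C/[C@H]2C[C@H](O[Si](C(C)(C)C)(C(C)(C)C)O2)C=C)ccc1OCc1ccccc1 | intermediate
8 | bis(pinacolato)diboron | CC1(C)OB(OC1(C)C)B1OC(C)(C)C(C)(C)O1 | starting material
9 | 1-(benzyloxy)-4-bromobenzene | Brc1ccc(OCc2ccccc2)cc1 | starting material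
10 | (1E,3R,5S,6S)-1-(4-benzyloxy-3-methoxyphenyl)-6,7-bis(4,4,5,5-tetramethyl-1,3,2-dioxaborolan-2-yl)hept-1-ene-3,5-diol 3,5-O-di-tert-butylsilylene | COc1cc(/C=C/[C@H]2C[C@H](O[Si](C(C)(C)C)(C(C)(C)C)O2)[C@@H](B3OC(C)(C)C(C)(C)O3)CB3OC(C)(C)C(C)(C)O3)ccc1OCc1ccccc1 | intermediate
11 | (1E,3R,5S,6S)-1-(4-benzyloxy-3-methoxyphenyl)-7-(4-benzyloxyphenyl)-6-(4,4,5,5-tetramethyl-1,3,2-dioxaborolan-2-yl)hept-1-ene-3,5-diol 3,5-O-di-tert-butylsilylene | COc1cc(/C=C/[C@H]2C[C@H](O[Si](C(C)(C)C)(C(C)(C)C)O2)[C@@H](B3OC(C)(C)C(C)(C)O3)Cc2ccc(OCc3ccccc3)cc2)ccc1OCc1ccccc1 | intermediate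
12 | (1E,3R,5S,6S)-1-(4-benzyloxy-3-methoxyphenyl)-7-(4-benzyloxyphenyl)hept-1-ene-3,5,6-triol 3,5-O-di-tert-butylsilylene | COc1cc(/C=C/[C@H]2C[C@H](O[Si](C(C)(C)C)(C(C)(C)C)O2)[C@@H](O)Cc2ccc(OCc3ccccc3)cc2)ccc1OCc1ccccc1 | intermediate
13 | (3S,5S,6S)-1-(4-hydroxy-3-methoxyphenyl)-7-(4-hydroxyphenyl)heptane-3,5,6-triol 3,5-O-di-tert-butylsilylene | COc1cc(CC[C@H]2C[C@H](O[Si](C(C)(C)C)(C(C)(C)C)O2)[C@@H](O)Cc2ccc(O)cc2)ccc1O | intermediate
14 | (3S,5S,6S)-1-(4-hydroxy-3-methoxyphenyl)-7-(4-hydroxyphenyl)heptane-3,5,6-triol | COc1cc(CC[C@H](O)C[C@H](O)[C@@H](O)Cc2ccc(O)cc2)ccc1O | target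

**Step count**

Total: 6 steps. Longest linear sequence: 5 steps (steps 1, 3, 4, 5, 6 from compound 1; equally steps 2, 3, 4, 5, 6 from compound 4).

**Steps most likely to fail**

Step 3. The catalyst may discriminate poorly between the two enantiotopic alkene carbons. Ring-opening polymerisation of 3, or secondary cross-metathesis of the new vinyl group, may also outrun chain transfer to the styrene. The fallback uses known chemistry only, sets out from 6 and returns at 7. Cross-metathesis of 6 with but-3-en-2-one (second-generation Hoveyda–Grubbs catalyst RuCl2(H2IMes)(=CH-2-iPrOC6H4), CH2Cl2, 40 °C) should give (E)-4-[4-(benzyloxy)-3-methoxyphenyl]but-3-en-2-one F1. Enolisation with (+)-Ipc2BCl and Et3N in Et2O should give the bis(isopinocampheyl)boron enolate F2. Its Paterson aldol addition to acrolein at −78 °C, with oxidative work-up, should give (1E,5S)-1-[4-(benzyloxy)-3-methoxyphenyl]-5-hydroxyhepta-1,6-dien-3-one F3; the Ipc2BCl antipode is to be matched to the 5S carbinol. Narasaka–Prasad reduction (Et2BOMe, NaBH4, THF/MeOH, −78 °C) delivers hydride to the boron chelate and should give (1E,3R,5S)-1-[4-(benzyloxy)-3-methoxyphenyl]hepta-1,6-diene-3,5-diol F4. Silylene formation with 2 and 2,6-lutidine then leads to 7. Only moderate enantiomeric purity is to be expected from the methyl ketone aldol, so an upgrade by crystallisation at the diol stage may be needed.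

Step 4. In the hot aqueous KOH coupling, the oxygen-flanked bis(boronate) may undergo β-elimination or protodeboronation, and the silylene may be opened hydrolytically, before the primary C–B bond transmetalates. The fallback sets out from 10, made by the same diboration, and returns at 12. Direct oxidation of 10 (NaOH, H2O2, 0 °C) should give (1E,3R,5S,6S)-1-(4-benzyloxy-3-methoxyphenyl)hept-1-ene-3,5,6,7-tetraol 3,5-O-di-tert-butylsilylene F5. Selective sulfonylation of the primary hydroxyl (TsCl, Et3N, catalytic Bu2SnO, CH2Cl2) should give the 7-O-p-toluenesulfonate of that tetraol F6. K2CO3 in MeOH closes (1E,3R,5S,6S)-1-(4-benzyloxy-3-methoxyphenyl)-6,7-epoxyhept-1-ene-3,5-diol 3,5-O-di-tert-butylsilylene F7 without touching the C6–O bond. 4-(Benzyloxy)phenylmagnesium bromide F8, made from 9 and Mg in THF, opens the epoxide at C7 with catalytic CuI at −30 °C and gives 12. C6 epimers from imperfect face selection could be separated at the diol stage.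

Step 5. Hydrogenolysis of the allylic C3–O bond may compete with saturation of C1=C2 on palladium, which would give a 3-deoxy by-product. The fallback sets out from 12 and returns at 13. Diimide reduction (2-nitrobenzenesulfonyl hydrazide, Et3N, CH2Cl2, rt) saturates the alkene without a metal surface and should give (3S,5S,6S)-1-(4-benzyloxy-3-methoxyphenyl)-7-(4-benzyloxyphenyl)heptane-3,5,6-triol 3,5-O-di-tert-butylsilylene F9. With the allylic system gone, its benzyl ethers are cleaved with H2 and 10% Pd/C in EtOAc to give 13.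

**Further compounds**

F1 | step 3 | (E)-4-[4-(benzyloxy)-3-methoxyphenyl]but-3-en-2-one | COc1cc(/C=C/C(C)=O)ccc1OCc1ccccc1
F2 | step 3 | bis[(1S,2R,3S,5S)-isopinocampheyl]boron enolate of F1 | COc1cc(/C=C/C(=C)OB([C@H]2C[C@H]3C[C@@H]([C@@H]2C)C3(C)C)[C@H]2C[C@H]3C[C@@H]([C@@H]2C)C3(C)C)ccc1OCc1ccccc1
F3 | step 3 | (1E,5S)-1-[4-(benzyloxy)-3-methoxyphenyl]-5-hydroxyhepta-1,6-dien-3-one | COc1cc(/C=C/C(=O)C[C@H](O)C=C)ccc1OCc1ccccc1
F4 | step 3 | (1E,3R,5S)-1-[4-(benzyloxy)-3-methoxyphenyl]hepta-1,6-diene-3,5-diol | COc1cc(/C=C/[C@H](O)C[C@H](O)C=C)ccc1OCc1ccccc1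
F5 | step 4 | (1E,3R,5S,6S)-1-(4-benzyloxy-3-methoxyphenyl)hept-1-ene-3,5,6,7-tetraol 3,5-O-di-tert-butylsilylene | COc1cc(/C=C/[C@H]2C[C@H](O[Si](C(C)(C)C)(C(C)(C)C)O2)[C@@H](O)CO)ccc1OCc1ccccc1
F6 | step 4 | 7-O-p-toluenesulfonate of F5 | COc1cc(/C=C/[C@H]2C[C@H](O[Si](C(C)(C)C)(C(C)(C)C)O2)[C@@H](O)COS(=O)(=O)c2ccc(C)cc2)ccc1OCc1ccccc1
F7 | step 4 | (1E,3R,5S,6S)-1-(4-benzyloxy-3-methoxyphenyl)-6,7-epoxyhept-1-ene-3,5-diol 3,5-O-di-tert-butylsilylene | COc1cc(/C=C/[C@H]2C[C@H](O[Si](C(C)(C)C)(C(C)(C)C)O2)[C@@H]2CO2)ccc1OCc1ccccc1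
F8 | step 4 | 4-(benzyloxy)phenylmagnesium bromide | Br[Mg]c1ccc(OCc2ccccc2)cc1
F9 | step 5 | (3S,5S,6S)-1-(4-benzyloxy-3-methoxyphenyl)-7-(4-benzyloxyphenyl)heptane-3,5,6-triol 3,5-O-di-tert-butylsilylene | COc1cc(CC[C@H]2C[C@H](O[Si](C(C)(C)C)(C(C)(C)C)O2)[C@@H](O)Cc2ccc(OCc3ccccc3)cc2)ccc1OCc1ccccc1
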